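**Plan**

- Retrosynthesis: the four phenols are unmasked last (benzyl ethers on ring C, a methoxymethyl ether on ring B). Ring B is then cut at two neighbouring bonds, the B5–C1′ biaryl bond and the B4–O bond.
- Enabling feature: ring B (C1 phenethyl, C3–O, C4–O, C5–aryl) carries three contiguous substituents, so C4 and C5 can be the two carbons of an aryne flanked by the C3 oxygen.
- Each bibenzyl half is cut at its ArCH2–CH2Ar bond (Wittig olefination, then saturation), leading back to 3-fluoro-5-hydroxybenzaldehyde or 3,4-bis(benzyloxy)benzaldehyde and one shared phosphonium salt.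
- Forward: no ring is formed, since all four benzene rings are purchased. The two chains are built first, the halves are joined by aryne arylmagnesiation with oxygen trapping, and acid treatment followed by hydrogenolysis finishes the synthesis.
- Stereochemistry: the target has no stereocentre, its biaryl axis has only two ortho substituents and rotates freely, and the stilbene geometry is erased on reduction.

Key step: step 8

Remark: compounds 1, 3 and 6 are taken as purchasable. The Grignard reagent 10 is prepared as a titrated THF solution and is counted as a compound of the route.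

**Route**

Step 1
Reactants: 1 3-fluoro-5-hydroxybenzaldehyde
Product: 2 3-fluoro-5-(methoxymethoxy)benzaldehyde
Conditions: MOMCl, iPr2NEt, CH2Cl2, 0 °C → rt
Reagents that add atoms: chloromethyl methyl ether, COCCl
Why: O-alkylation of a phenol with MOMCl under amine base is a standard acetal protection that leaves the aldehyde and the aryl fluoride untouched.

Step 2
Reactants: 2 3-fluoro-5-(methoxymethoxy)benzaldehyde; 3 (3-methoxybenzyl)triphenylphosphonium chloride
Product: 4 1-fluoro-3-(methoxymethoxy)-5-[2-(3-methoxyphenyl)ethenyl]benzene (E/Z mixture)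
Conditions: KOtBu, THF, 0 °C → rt
Reagents that add atoms: none
Why: Wittig olefination of an aromatic aldehyde with a semi-stabilised benzylic ylide reliably gives the stilbene, and the E/Z mixture is acceptable because the double bond is saturated in the next step.

Step 3
Reactants: 4 1-fluoro-3-(methoxymethoxy)-5-[2-(3-methoxyphenyl)ethenyl]benzene
Product: 5 1-fluoro-3-(methoxymethoxy)-5-[2-(3-methoxyphenyl)ethyl]benzene
Conditions: H2 (1 atm), 10% Pd/C, EtOAc, rt
Reagents that add atoms: none
Why: catalytic hydrogenation of a stilbene over Pd/C is fast at atmospheric pressure, and the aryl C–F bond, the acetal and the methyl ether are inert under these conditions.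

Step 4
Reactants: 6 3,4-bis(benzyloxy)benzaldehyde
Product: 7 4,5-bis(benzyloxy)-2-bromobenzaldehyde
Conditions: Br2, NaOAc, AcOH, rt
Reagents that add atoms: bromine, BrBr
Why: electrophilic aromatic bromination of 3,4-dialkoxybenzaldehydes occurs at C6 (para to the C3 oxygen, ortho to the formyl group), and the acetate buffer keeps HBr from cleaving the benzyl ethers.

Step 5
Reactants: 7 4,5-bis(benzyloxy)-2-bromobenzaldehyde; 3 (3-methoxybenzyl)triphenylphosphonium chloride
Product: 8 1,2-bis(benzyloxy)-4-bromo-5-[2-(3-methoxyphenyl)ethenyl]benzene (E/Z mixture)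
Conditions: KOtBu, THF, 0 °C → rt
Reagents that add atoms: none
Why: the same Wittig olefination as in step 2 tolerates the ortho bromine and the benzyl ethers, and the alkene geometry is again irrelevant.

Step 6
Reactants: 8 1,2-bis(benzyloxy)-4-bromo-5-[2-(3-methoxyphenyl)ethenyl]benzene
Product: 9 1,2-bis(benzyloxy)-4-bromo-5-[2-(3-methoxyphenyl)ethyl]benzene
Conditions: p-toluenesulfonyl hydrazide (excess), NaOAc, DME/H2O, reflux
Reagents that add atoms: none
Why: diimide reduction transfers two hydrogens to the non-polar C=C bond in a concerted syn fashion and cannot touch the aryl bromide or the benzyl ethers, which hydrogenation over palladium would endanger.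

Step 7
Reactants: 9 1,2-bis(benzyloxy)-4-bromo-5-[2-(3-methoxyphenyl)ethyl]benzene
Product: 10 [4,5-bis(benzyloxy)-2-[2-(3-methoxyphenyl)ethyl]phenyl]magnesium bromide (THF solution, titrated, used directly)
Conditions: Mg turnings, cat. 1,2-dibromoethane, THF, reflux
Reagents that add atoms: magnesium, [Mg]
Why: Grignard formation by oxidative insertion of magnesium into the aryl C–Br bond is compatible with aryl alkyl ethers and benzyl ethers, which are the only other functions present.

Step 8
Reactants: 5 1-fluoro-3-(methoxymethoxy)-5-[2-(3-methoxyphenyl)ethyl]benzene; 10 [4,5-bis(benzyloxy)-2-[2-(3-methoxyphenyl)ethyl]phenyl]magnesium bromide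
Product: 15 2-[4,5-bis(benzyloxy)-2-[2-(3-methoxyphenyl)ethyl]phenyl]-6-(methoxymethoxy)-4-[2-(3-methoxyphenyl)ethyl]phenol, via ortho-lithiated fluoroarene 11 (not isolated), via 3-(methoxymethoxy)aryne 12 (not isolated), via biarylmagnesium bromide 13 (not isolated), via dimethyl biarylboronate 14 (not isolated)
Conditions: 5, n-BuLi, THF, −78 °C; then 10 (about 2 equiv), −78 °C → rt; B(OMe)3, −78 °C → rt; AcOH, 30% aq. H2O2, 0 °C → rt
Reagents that add atoms: n-butyllithium, [Li]CCCC (lithium of 11 only); trimethyl borate, COB(OC)OC (boron and methoxy groups of 14 only); hydrogen peroxide, OO (the B4 oxygen of 15)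
Why: n-BuLi removes the B4 hydrogen, the only one flanked by both fluorine and the acetal oxygen (cooperative directed ortho-metalation), and on warming 11 expels LiF to give aryne 12 across B4–B5. The aryl Grignard 10 adds to the strained triple bond (aryne carbomagnesiation), forming the B5–C1′ biaryl bond and leaving magnesium on B4 in 13, which B(OMe)3 captures as boronate 14; hydroperoxide then triggers the 1,2-shift of the aryl group from boron to oxygen that creates the B4–O bond. The closest known reaction type is the addition of aryl Grignard reagents to 3-alkoxyarynes released from ortho-lithiated fluoroarenes with electrophilic quench of the ortho-metalated biaryl, joined here to the classical borate–peroxide conversion of arylmagnesium halides into phenols. No ring is closed and no stereocentre is formed. The step needs regioselective addition, which is secured by the inductively withdrawing B3 oxygen: it polarises and distorts the aryne so that the nucleophile attacks the distal carbon B5 and the negative charge develops on B4 beside oxygen, where the acetal can also chelate the metal. Self-addition of 11 to the aryne is held back by the excess of 10, and because B4 is by far the most acidic site, the anisole rings, the benzylic positions and B2/B6 should not be metalated at −78 °C.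

Step 9
Reactants: 15 2-[4,5-bis(benzyloxy)-2-[2-(3-methoxyphenyl)ethyl]phenyl]-6-(methoxymethoxy)-4-[2-(3-methoxyphenyl)ethyl]phenol
Product: 16 3-[4,5-bis(benzyloxy)-2-[2-(3-methoxyphenyl)ethyl]phenyl]-5-[2-(3-methoxyphenyl)ethyl]benzene-1,2-diol
Conditions: HCl (2 M aq.), MeOH/THF, 40 °C, argon
Reagents that add atoms: none
Why: acid-catalysed acetal exchange in methanol removes the methoxymethyl group as dimethoxymethane, while benzyl and methyl aryl ethers are stable to dilute HCl at this temperature.

Step 10
Reactants: 16 3-[4,5-bis(benzyloxy)-2-[2-(3-methoxyphenyl)ethyl]phenyl]-5-[2-(3-methoxyphenyl)ethyl]benzene-1,2-diol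
Product: 17 Isoplagilin, 3-[4,5-dihydroxy-2-[2-(3-methoxyphenyl)ethyl]phenyl]-5-[2-(3-methoxyphenyl)ethyl]benzene-1,2-diol
Conditions: H2 (1 atm), 10% Pd/C, EtOAc/MeOH, rt; filtration under argon
Reagents that add atoms: none
Why: hydrogenolysis of benzyl aryl ethers over Pd/C leaves aryl methyl ethers and the bibenzyl chains intact and forms only toluene, so the air-sensitive bis-catechol should be obtained by filtration and evaporation.

**Compound list**

1 | 3-fluoro-5-hydroxybenzaldehyde | O=Cc1cc(O)cc(F)c1 | starting material
2 | 3-fluoro-5-(methoxymethoxy)benzaldehyde | COCOc1cc(F)cc(C=O)c1 | intermediate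
3 | (3-methoxybenzyl)triphenylphosphonium chloride | COc1cccc(C[P+](c2ccccc2)(c2ccccc2)c2ccccc2)c1.[Cl-] | starting material
4 | 1-fluoro-3-(methoxymethoxy)-5-[2-(3-methoxyphenyl)ethenyl]benzene (E/Z mixture) | COCOc1cc(F)cc(C=Cc2cccc(OC)c2)c1 | intermediate
5 | 1-fluoro-3-(methoxymethoxy)-5-[2-(3-methoxyphenyl)ethyl]benzene | COCOc1cc(F)cc(CCc2cccc(OC)c2)c1 | intermediate
6 | 3,4-bis(benzyloxy)benzaldehyde | O=Cc1ccc(OCc2ccccc2)c(OCc2ccccc2)c1 | starting material
7 | 4,5-bis(benzyloxy)-2-bromobenzaldehyde | O=Cc1cc(OCc2ccccc2)c(OCc2ccccc2)cc1Br | intermediate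
8 | 1,2-bis(benzyloxy)-4-bromo-5-[2-(3-methoxyphenyl)ethenyl]benzene (E/Z mixture) | COc1cccc(C=Cc2cc(OCc3ccccc3)c(OCc3ccccc3)cc2Br)c1 | intermediate
9 | 1,2-bis(benzyloxy)-4-bromo-5-[2-(3-methoxyphenyl)ethyl]benzene | COc1cccc(CCc2cc(OCc3ccccc3)c(OCc3ccccc3)cc2Br)c1 | intermediate
10 | [4,5-bis(benzyloxy)-2-[2-(3-methoxyphenyl)ethyl]phenyl]magnesium bromide | Br[Mg]c1cc(OCc2ccccc2)c(OCc2ccccc2)cc1CCc1cccc(OC)c1 | intermediate
11 | [2-fluoro-6-(methoxymethoxy)-4-[2-(3-methoxyphenyl)ethyl]phenyl]lithium | COCOc1cc(CCc2cccc(OC)c2)cc(F)c1[Li] | intermediate (not isolated)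
12 | 3-(methoxymethoxy)-5-[2-(3-methoxyphenyl)ethyl]benzyne (1,2-didehydrobenzene) | COCOC1=CC(CCc2cccc(OC)c2)=CC#C1 | intermediate (not isolated)
13 | [2-[4,5-bis(benzyloxy)-2-[2-(3-methoxyphenyl)ethyl]phenyl]-6-(methoxymethoxy)-4-[2-(3-methoxyphenyl)ethyl]phenyl]magnesium bromide | COCOc1cc(CCc2cccc(OC)c2)cc(-c2cc(OCc3ccccc3)c(OCc3ccccc3)cc2CCc2cccc(OC)c2)c1[Mg]Br | intermediate (not isolated)
14 | dimethyl [2-[4,5-bis(benzyloxy)-2-[2-(3-methoxyphenyl)ethyl]phenyl]-6-(methoxymethoxy)-4-[2-(3-methoxyphenyl)ethyl]phenyl]boronate | COCOc1cc(CCc2cccc(OC)c2)cc(-c2cc(OCc3ccccc3)c(OCc3ccccc3)cc2CCc2cccc(OC)c2)c1B(OC)OC | intermediate (not isolated)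
15 | 2-[4,5-bis(benzyloxy)-2-[2-(3-methoxyphenyl)ethyl]phenyl]-6-(methoxymethoxy)-4-[2-(3-methoxyphenyl)ethyl]phenol | COCOc1cc(CCc2cccc(OC)c2)cc(-c2cc(OCc3ccccc3)c(OCc3ccccc3)cc2CCc2cccc(OC)c2)c1O | intermediate
16 | 3-[4,5-bis(benzyloxy)-2-[2-(3-methoxyphenyl)ethyl]phenyl]-5-[2-(3-methoxyphenyl)ethyl]benzene-1,2-diol | Oc1cc(CCc2cccc(OC)c2)cc(-c2cc(OCc3ccccc3)c(OCc3ccccc3)cc2CCc2cccc(OC)c2)c1O | intermediate
17 | Isoplagilin, 3-[4,5-dihydroxy-2-[2-(3-methoxyphenyl)ethyl]phenyl]-5-[2-(3-methoxyphenyl)ethyl]benzene-1,2-diol | COc1cccc(CCc2cc(O)c(O)c(-c3cc(O)c(O)cc3CCc3cccc(OC)c3)c2)c1 | target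

**Step count and risks**

Total step count: 10. Longest linear sequence: 7 steps (steps 4, 5, 6, 7, 8, 9, 10 from compound 6).

Steps most likely to fail:

Step 8. The crowded B4 aryl group, flanked by the acetal oxygen and the ortho-substituted ring C, may transfer from magnesium to boron only incompletely. It competes with the surplus of 10 for the borate, and the peroxide stage may over-oxidise the electron-rich phenol, so the biaryl would form without clean installation of the B4 oxygen. The fallback sets out from 13, generated from 5 and 10 exactly as in step 8. It is quenched with iodine, a small and fast electrophile, to give the isolable aryl iodide 1,2-bis(benzyloxy)-4-[2-iodo-3-(methoxymethoxy)-5-[2-(3-methoxyphenyl)ethyl]phenyl]-5-[2-(3-methoxyphenyl)ethyl]benzene F1. After purification, the C–I bond is converted into the C–OH bond by palladium-catalysed hydroxylation (Pd2(dba)3, 2-di-tert-butylphosphino-2′,4′,6′-triisopropylbiphenyl, KOH, 1,4-dioxane/H2O, 100 °C, then mild acidification). The oxygen is thus introduced by C–O reductive elimination at palladium instead of an aryl shift on boron, and the route is rejoined at 15.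

Step 7. Magnesium insertion into the electron-rich aryl bromide may initiate sluggishly and be accompanied by Wurtz-type homocoupling or protonation, giving a reagent solution of low and uncertain titre. The fallback sets out from 9 and replaces oxidative insertion by halogen–metal exchange. Treatment with t-BuLi (2 equiv) in THF at −78 °C gives [4,5-bis(benzyloxy)-2-[2-(3-methoxyphenyl)ethyl]phenyl]lithium F2, which is transmetalated with MgBr2·OEt2 to return to the route at 10.

Step 6. Diimide may disproportionate faster than it reduces the ortho-substituted stilbene, so saturation stalls and residual alkene, hard to separate from the bibenzyl, is carried forward. The fallback sets out from 7 and avoids any alkene. Addition of 3-methoxybenzylmagnesium chloride (THF, −78 °C → 0 °C) to the aldehyde gives racemic 1-[4,5-bis(benzyloxy)-2-bromophenyl]-2-(3-methoxyphenyl)ethan-1-ol F3. Ionic deoxygenation (Et3SiH, CF3CO2H, CH2Cl2, 0 °C) proceeds through the benzylic cation stabilised by the para benzyloxy group and removes the hydroxyl, returning to the route at 9 and bypassing 8.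

Further compounds
F1 | step 8 | 1,2-bis(benzyloxy)-4-[2-iodo-3-(methoxymethoxy)-5-[2-(3-methoxyphenyl)ethyl]phenyl]-5-[2-(3-methoxyphenyl)ethyl]benzene | COCOc1cc(CCc2cccc(OC)c2)cc(-c2cc(OCc3ccccc3)c(OCc3ccccc3)cc2CCc2cccc(OC)c2)c1I
F2 | step 7 | [4,5-bis(benzyloxy)-2-[2-(3-methoxyphenyl)ethyl]phenyl]lithium | [Li]c1cc(OCc2ccccc2)c(OCc2ccccc2)cc1CCc1cccc(OC)c1
F3 | step 6 | 1-[4,5-bis(benzyloxy)-2-bromophenyl]-2-(3-methoxyphenyl)ethan-1-ol (racemic) | COc1cccc(CC(O)c2cc(OCc3ccccc3)c(OCc3ccccc3)cc2Br)c1
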